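Numbering the quinone ring C1 (C=O), C2 (OH), C3 (octadecyl), C4 (C=O), C5 (OMe), C6 (H), the ring is cut at C4–C5 and C2–C3. The key step exploits the 1,4-dicarbonyl relationship of C1 and C4 and the vinylogous ester O=C1–C6=C5–OMe: C4 is the formyl carbon of icosanal, C5 the β-carbon of methyl (E)-4-methoxy-2-oxobut-3-enoate. Both are electrophilic, so a thiazolium-derived carbene reverses the polarity of the aldehyde (Stetter addition); the ketone α-carbon (C3) then closes onto the ester carbon (C2) in a Dieckmann condensation. One flask thus gives the ring as its aromatic triol, which FeCl3 oxidises to the hydroxyquinone.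

Key step: step 3

Remark: the target is achiral and is written as its 2-hydroxy-1,4-dione tautomer; the only stereocentre on the way (in 6) forms racemic and is erased on aromatisation.

Step 1
Reactants: 1 icosan-1-ol
Product: 2 icosanal
Conditions: TEMPO (10 mol %), PhI(OAc)2 (1.1 equiv), CH2Cl2, 30 °C
Reagents that add atoms: none
Why: Oxoammonium-mediated (TEMPO/PhI(OAc)2) oxidation of an unhindered primary alcohol should stop at the aldehyde under anhydrous conditions, because no hydrate is available for further oxidation.

Step 2
Reactants: 3 methyl vinyl ether; 4 methyl chlorooxoacetate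
Product: 5 methyl (E)-4-methoxy-2-oxobut-3-enoate
Conditions: pyridine (1.1 equiv), CH2Cl2, −20 °C to rt
Reagents that add atoms: none
Why: Friedel–Crafts-type C-acylation of an enol ether: the nucleophilic terminal carbon of 3 attacks the acid chloride of 4 (far more reactive than its ester), and pyridine removes HCl from the β-chloro ether adduct to give the conjugated, thermodynamically preferred (E)-β-methoxy enone.

Step 3
Reactants: 2 icosanal; 5 methyl (E)-4-methoxy-2-oxobut-3-enoate
Product: 9 irisoquin, via Stetter adduct 6 (not isolated), via cyclohexanetrione 7 (not isolated), via benzenetriol 8 (not isolated)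
Conditions: 3-benzyl-5-(2-hydroxyethyl)-4-methylthiazolium chloride (20 mol %), Et3N (50 mol %), THF–MeOH (9:1), 60 °C, Ar; then NaOMe (3 equiv), MeOH, 0 °C to rt, Ar; then aq. HCl, FeCl3 (2.2 equiv), rt
Reagents that add atoms: none
Why: The thiazol-2-ylidene adds to the formyl carbon of 2 to give the Breslow intermediate, whose nucleophilic acyl carbon attacks C4 of 5 (the enone β-carbon, activated by the α-keto ester), and release of the carbene gives 1,4-diketone 6; this is a Stetter reaction, closest to the intermolecular Stetter additions to β,γ-unsaturated α-keto esters and the intramolecular ones to β-alkoxyacrylates, followed in the same flask by a condensation as in domino Stetter–aldol sequences. Methoxide then forms the enolate of the new ketone at C6 of 6, which attacks the ester carbon C1 in a 6-exo-trig Dieckmann condensation to give trione 7. Trione 7 enolises to the aromatic triol 8, which makes ring closure irreversible, and FeCl3 oxidises the two para-related hydroxyls to the quinone while the third remains as the enol OH. The stereocentre at C4 of 6 forms racemic and is destroyed on aromatisation, so no stereocontrol is needed. The step needs 1,4- over 1,2-addition (the cross-acyloin adduct at the keto carbonyl reverts under thiazolium catalysis, the Stetter adduct does not), retention of the methoxy group (in methanol any β-elimination is reversed at the same carbon, the β-position of the more electron-poor enone, and every alkoxy exchange is degenerate) and Claisen over aldol closure (the keto carbonyl is masked as its hemiketal in methoxide/methanol and its aldol adducts form reversibly, whereas the Claisen product aromatises).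

Compound list
1 | icosan-1-ol | CCCCCCCCCCCCCCCCCCCCO | starting material
2 | icosanal | CCCCCCCCCCCCCCCCCCCC=O | intermediate
3 | methyl vinyl ether (methoxyethene) | COC=C | starting material
4 | methyl chlorooxoacetate (methyl oxalyl chloride) | COC(=O)C(=O)Cl | starting material
5 | methyl (E)-4-methoxy-2-oxobut-3-enoate | CO/C=C/C(=O)C(=O)OC | intermediate
6 | methyl 4-methoxy-2,5-dioxotetracosanoate (racemic, not isolated) | CCCCCCCCCCCCCCCCCCCC(=O)C(OC)CC(=O)C(=O)OC | intermediate
7 | 5-methoxy-3-octadecylcyclohexane-1,2,4-trione (not isolated) | CCCCCCCCCCCCCCCCCCC1C(=O)C(=O)CC(OC)C1=O | intermediate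
8 | 5-methoxy-3-octadecylbenzene-1,2,4-triol (not isolated) | CCCCCCCCCCCCCCCCCCc1c(O)c(O)cc(OC)c1O | intermediate
9 | irisoquin (2-hydroxy-5-methoxy-3-octadecylcyclohexa-2,5-diene-1,4-dione) | CCCCCCCCCCCCCCCCCCC1=C(O)C(=O)C=C(OC)C1=O | target

Total step count: 3. Longest linear sequence: 2 steps (1 → 2 → 9, or 3 + 4 → 5 → 9).

Steps most likely to fail

Step 3. Three processes can derail the cascade. Methoxide can be lost by β-elimination from the Stetter intermediate and re-added unselectively. The ketone enolate can close in a five-membered aldol condensation on the keto carbonyl instead of the six-membered Claisen closure on the ester. The aldehyde can be consumed by self-acyloin coupling. The fallback sets out from 2 and comes back at 9; it builds the ring by classical Claisen chemistry with no polarity reversal. Addition of 1-ethoxyvinyllithium (ethyl vinyl ether, t-BuLi, THF, −78 °C) to 2 should give 2-ethoxydocos-1-en-3-ol F1, which dilute aq. HCl hydrolyses to 3-hydroxydocosan-2-one F2. Oxidation with Dess–Martin periodinane in CH2Cl2 should give docosane-2,3-dione F3. Double Claisen condensation of F3 with dimethyl oxalate (NaOMe, MeOH–THF), first at the methyl group and then ring-closing at C4, should give 2,5-dihydroxy-3-octadecylcyclohexa-2,5-diene-1,4-dione F4. Acid-catalysed etherification (MeOH, cat. H2SO4, rt) should then methylate the unhindered vinylogous acid next to the ring CH in preference to the one flanked by the octadecyl chain, giving 9.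

Step 2. The volatile enol ether can oligomerise under the liberated acid or escape before acylation, and the β-chloro ether adduct may not lose HCl completely. The fallback sets out from 3 and comes back at 5. Compound 3 is condensed into neat oxalyl chloride (0 °C to rt) without base; the adduct loses HCl on warming and distillation to give (E)-4-methoxy-2-oxobut-3-enoyl chloride F5, which is quenched with methanol (CH2Cl2, 0 °C) to give 5.

Step 1. The waxy alcohol dissolves slowly, which favours over-oxidation and ester formation through the hemiacetal. The fallback sets out from 1 and comes back at 2; it replaces dehydrogenation by oxygen transfer to an alkyl halide, which cannot over-oxidise. Appel bromination of 1 (CBr4, PPh3, CH2Cl2) should give 1-bromoicosane F6, and Ganem oxidation of F6 with trimethylamine N-oxide (DMSO, 60 °C) should give 2.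

Further compounds
F1 | step 3 | 2-ethoxydocos-1-en-3-ol (racemic) | CCCCCCCCCCCCCCCCCCCC(O)C(=C)OCC
F2 | step 3 | 3-hydroxydocosan-2-one (racemic) | CCCCCCCCCCCCCCCCCCCC(O)C(C)=O
F3 | step 3 | docosane-2,3-dione | CCCCCCCCCCCCCCCCCCCC(=O)C(C)=O
F4 | step 3 | 2,5-dihydroxy-3-octadecylcyclohexa-2,5-diene-1,4-dione | CCCCCCCCCCCCCCCCCCC1=C(O)C(=O)C=C(O)C1=O
F5 | step 2 | (E)-4-methoxy-2-oxobut-3-enoyl chloride | CO/C=C/C(=O)C(=O)Cl
F6 | step 1 | 1-bromoicosane | CCCCCCCCCCCCCCCCCCCCBr
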